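At early times the eta run shows target at 0.2 % after 0.250 min, while substrate has already fallen to 78.1 %, so a step must lie between the two. The next rung is the loss of substrate. I read a first-order constant of 0.895 /min from the eta run and 0.926 /min from the gamma run, which gives a half-life near 0.774 min. Then comes the stop. In the gamma run target reads highest at 2.50 min, yet 0.338 M of substrate still stands there, so substrate is not what ends target's rise in that flask. The slowest rung is the asked time, 5.0 min, which is longer than the gamma run took to stop, so I expect each new flask to stand on its plateau.

| flask | substrate | partner | remark | time |
|---|---|---|---|---|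
| eta | 0.98 M | 0.72 M | run made earlier |  |
| gamma | 2.6 M | 0.72 M | run made earlier |  |
| Saturday's | 0.80 M | 0.720 M |  | 5.0 min |
| Friday's | 1.2 M | 0.720 M |  | 5.0 min |
| Sunday's | 2.0 M | 0.720 M |  | 5.0 min |

- eta (time / min: target / %, substrate / %): 0.250: 0.2, 78.1; 0.500: 4.2, 61.5; 0.833: 9.7, 43.7; 1.33: 19.3, 28.3; 2.00: 30.7, 16.3; 4.00: 44.6, 4.8
- gamma (time / min: target / %, substrate / %): 0.667: 4.9, 51.9; 1.33: 11.7, 26.6; 2.00: 15.4, 15.1; 2.50: 17.8, 13.0; 3.00: 16.3, 8.2; 4.00: 15.5, 6.1

(readings scatter by 1 percentage point)

- the numbers in the tables scatter with a standard deviation of 1 percentage point
- "hardly changes" means that all values lie within two and a half points (for a concentration: within two and a half percent of the largest)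
- a step back or a flat step of under half a percent of the largest counts as no turn

* [target] at the end for Saturday's, Friday's, Sunday's, in this order
* the shape of the row from first to last (falls all the way / hardly changes / rises all the way / rises, then falls / falls, then rises)

The rate of target over the rate of partner's loss changes during a run, as target's lag shows, so I divide amounts instead: time drops out, and what stays is a plain ratio. I call it the partner yield φ: c(target) on the plateau over c(partner) charged. The mean of the gamma readings from 2.50 min to 4.00 min gives φ = 0.597. The eta run, on a different substrate charge, gives 0.607 at 4.00 min. So I take partner as the limiting reagent. Each new flask holds 0.720 M of partner, which puts c(target) near 0.430 M, and even Saturday's substrate charge is larger than that. My own row is therefore flat.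

The forecast differs: it gives 0.4 M, 0.48 M and 0.45 M, with the shape "rises, then falls", and it holds that “excess intermediate probably destroys target or wastes partner”.

The flask gives 0.422 M, 0.456 M and 0.440 M, with the shape "rises, then falls", as the forecast said and against my flat row. The steps are these:

    substrate ⇌ open intermediate (K = 15.0, k = 0.0170 /s)
    2 second intermediate → homo product (k = 0.00170 /M/s)
    partner → second intermediate (k = 0.0220 /s)
    partner + target → over-reaction product (k = 0.0540 /M/s)
    open intermediate + second intermediate ⇌ target (K = 32.0 /M, k = 0.0320 /M/s)

In Sunday's flask partner stands at 0 % of its charge at 5.00 min, and it is the first to run out. Sunday's partner yield comes to 0.611, against φ of 0.597. Friday's comes to 0.633.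

(The runs stem from a simulated flask with constants of no real substance; scatter was added.)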